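The constants of this chemistry are not in hand, so I read one from the earlier runs; with 1 equiv of second substrate, a percent of the starting material charged is also a percent of second substrate.

| setting | oak | cedar | ash | alder | summer | spring | noon | midnight |
|---|---|---|---|---|---|---|---|---|
| starting material | 0.30 M | 0.20 M | 0.45 M | 0.30 M | 0.30 M | 0.30 M | 0.30 M (fed, over 30 min) | 0.30 M (in portions, 3, over 30 min) |
| reagent | 2 equiv | 2 equiv | 2 equiv | 4 equiv | 2.00 equiv | 2.00 equiv | 2.00 equiv | 2.00 equiv |
| second substrate | 1 equiv | 1 equiv | 1 equiv | 1 equiv | 1.00 equiv (fed, over 30 min) | 1.00 equiv | 1.00 equiv | 1.00 equiv |
| remark | run made earlier | run made earlier | run made earlier | run made earlier | all else is in the flask from the start; the feed brings no volume worth counting | everything together at the start | all else is in the flask from the start; the feed brings no volume worth counting | first portion at the start, last at 30 min |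
| time |  |  |  |  | 80 min | 80 min | 80 min | 80 min |

| run | time / min | cross product / % | target / % |
|---|---|---|---|
| oak | 12.0 | 34 | 24 |
| oak | 25.0 | 42 | 30 |
| oak | 30.0 | 44 | 33 |
| oak | 50.0 | 47 | 31 |
| oak | 60.0 | 50 | 35 |
| oak | 80.0 | 51 | 35 |
| cedar | 6.00 | 20 | 14 |
| cedar | 15.0 | 31 | 23 |
| cedar | 20.0 | 34 | 23 |
| cedar | 30.0 | 40 | 30 |
| cedar | 40.0 | 43 | 32 |
| cedar | 50.0 | 47 | 31 |
| ash | 2.50 | 19 | 17 |
| ash | 8.00 | 33 | 28 |
| ash | 15.0 | 42 | 30 |
| ash | 20.0 | 43 | 29 |
| ash | 30.0 | 45 | 34 |
| ash | 40.0 | 50 | 30 |
| ash | 50.0 | 51 | 31 |
| alder | 10.0 | 28 | 36 |
| alder | 20.0 | 30 | 40 |
| alder | 30.0 | 36 | 41 |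
| alder | 40.0 | 39 | 42 |
| alder | 50.0 | 40 | 43 |

(readings scatter by 2 percentage points)

- the earlier runs were read with a standard deviation of 2 percentage points
- a reading or a percentage of target counts all its forms, free or not

1. the flask that comes out highest in amount of cross product, in percent of the starting material charged, or "all alike" when all lie within 1.5 percentage points (summer / spring / noon / midnight / all alike)
2. cross product at the end, in percent of the starting material charged, summer
3. cross product at the end, in percent of the starting material charged, spring
4. cross product at the end, in percent of the starting material charged, noon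
5. cross product at the end, in percent of the starting material charged, midnight

At 50.0 min the oak run reads 47% of cross product, and the alder run, with 4 equiv of reagent in place of 2 equiv, reads 40%, less, so I take it that starting material and reagent compete for second substrate. The oak run ends at 51% of cross product, and I count the other 49.0% as lost, though some may still stand in the flask:

G = (51% / 49.0%) × 2 = 2.08

This is my capture constant, a selectivity factor: the odds of second substrate reaching cross product rather than going away, per unit of [starting material]/[reagent]. The alder run's last reading gives 2.67, so it is rough.

Now noon in slow motion. In the first instants, at 2.82 min, the feed has delivered 9.39% of the charge, and I take reagent as charged: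

odds = G × 9.39% / 2.00 = 0.0978

So in noon the loss of second substrate runs at 10.2 times its capture. In the middle, the odds reach one near 28.8 min with reagent as charged, yet the oak run already reads 34% of cross product at 12.0 min, earlier than the feed of noon ends, so I expect the second substrate of noon to be lost during the feed. At the end, the cross product of noon can grow from the second substrate that has outlasted that opening.

With reagent as charged, the first portion of midnight starts at odds of 0.347, and spring, which is the oak recipe, starts at 1.04, while noon is still at 0.0978 at 2.82 min, so noon opens lowest. The second substrate of summer first meets the same odds of 1.04 as spring, so I expect spring near 51%, summer close to it, then midnight, and noon last.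

The forecast parts from me: noon highest, with summer 39%, spring 52%, noon 56% and midnight 54%, on the ground that “Feeding SM should suppress this, with selectivity otherwise unchanged”.

The flasks give summer 50.5%, spring 52.0%, noon 45.1% and midnight 45.9%, so spring comes highest.

    starting material + reagent → target (k = 0.120 M⁻¹ min⁻¹)
    second substrate + reagent → second product (k = 0.170 M⁻¹ min⁻¹)
    starting material + second substrate → cross product (k = 0.270 M⁻¹ min⁻¹)
    2 reagent → homo dimer (k = 0.160 M⁻¹ min⁻¹)
    second substrate + target ⇌ idle adduct, settled at all times (K = 1.70 M⁻¹)

In noon at 2.82 min, second substrate goes to second product 9.2 times as fast as to cross product, where G gave 10.2, and half of that step's turnover up to the asked time is done by 4.38 min. Summer at 30.0 min holds 29.8% of starting material and 7.88% of its reagent, so G gives odds of 3.94, and up to 80.0 min summer gains 3.10 cross product for each second product.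

The earlier runs and the new flask were computed with constants of no real substance.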